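**Retrosynthetic overview**
1. C12–C13 bond and the 12R carbinol: made last, by reagent-controlled 2-isopropylallylboration of the bis-epoxy enal 19 (C6 unit from 2,3-dimethylbut-1-ene).
2. Both oxiranes: closed in one flask by chiral-dioxirane double epoxidation of the 2E and 6Z olefins of hydroxy trienal 16, as an epoxidase would oxidise the polyene. The 6,7-oxirane is expected to form first and the 2,3-oxirane second; the electron-poor enal olefin stays.
3. 16 comes from (2E,6Z)-farnesyl acetate 13 by allylic oxidation of the E-methyl group and deacetylation.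
4. 13 comes from nerol (which supplies the 6Z olefin), propyne (C3 unit), a methyl group (Zr-catalysed methylalumination, sets 2E) and formaldehyde (C1).

Assumption: locants count the main chain from the CH2OH carbon (C1); the SMILES is read as 2R,3R (trans oxirane), 6R,7S (cis oxirane, hence a 6Z olefin precursor), 10E, 12R.

**Step 1**
Reactants: 1 nerol [(2Z)-3,7-dimethylocta-2,6-dien-1-ol]; 2 phosphorus tribromide
Product: 3 neryl bromide [(2Z)-1-bromo-3,7-dimethylocta-2,6-diene]
Conditions: PBr3 (0.4 equiv), Et2O, −10 °C, 30 min; used crude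
Reagents that add atoms: phosphorus tribromide, BrP(Br)Br
Why: SN2 bromination of the primary allylic alcohol through its phosphite ester at low temperature keeps the 2Z olefin and avoids allylic transposition.

**Step 2**
Reactants: 3 neryl bromide; 4 propyne
Product: 6 (5Z)-6,10-dimethylundeca-5,9-dien-1-yne, via lithium acetylide 5 (not isolated)
Conditions: propyne (1.6 equiv), n-BuLi (3.2 equiv), TMEDA, Et2O–hexane, −78 °C → rt; then 3, THF, −78 → 0 °C; H2O
Reagents that add atoms: propyne, CC#C
Why: Alkylation of the propargyl dianion (1,3-dilithiopropyne) at its sp3 carbanion by SN2 displacement of the primary allylic bromide gives the terminal 1,5-enyne directly after protonation, with the Z olefin untouched.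

**Step 3**
Reactants: 6 (5Z)-6,10-dimethylundeca-5,9-dien-1-yne; 7 trimethylaluminium; 8 paraformaldehyde; 9 acetic anhydride
Product: 13 (2E,6Z)-farnesyl acetate [(2E,6Z)-3,7,11-trimethyldodeca-2,6,10-trien-1-yl acetate], via alkenyldimethylalane 10 (not isolated), via lithium alkenylaluminate 11 (not isolated), via lithium alkoxyaluminate 12 (not isolated)
Conditions: Me3Al (2.5 equiv), Cp2ZrCl2 (25 mol %), CH2Cl2, rt; evaporate; n-BuLi (1.0 equiv), THF–hexane, −78 → 0 °C; (CH2O)n, rt; then Ac2O (5 equiv), pyridine, DMAP, 0 °C → rt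
Reagents that add atoms: trimethylaluminium, C[Al](C)C; paraformaldehyde, C=O; acetic anhydride, CC(=O)OC(C)=O
Why: Negishi zirconium-catalysed syn-carboalumination of the terminal alkyne sets the 2E trisubstituted olefin (>98:2), the alkenylalanate is hydroxymethylated by formaldehyde, and the aluminium alkoxide is acetylated in the flask as in reductive-acetylation protocols.

**Step 4**
Reactants: 13 (2E,6Z)-farnesyl acetate; 14 selenium dioxide
Product: 15 (2E,6Z,10E)-3,7,11-trimethyl-12-oxododeca-2,6,10-trien-1-yl acetate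
Conditions: SeO2 (1.2 equiv), 95% EtOH, reflux, 1.5 h
Reagents that add atoms: selenium dioxide, O=[Se]=O
Why: Riley allylic oxidation (ene reaction, then 2,3-sigmatropic shift) attacks the terminal, most accessible trisubstituted olefin at its E-methyl group and gives the E-enal, while the 2,3-olefin is deactivated by the allylic acetate.

**Step 5**
Reactants: 15 (2E,6Z,10E)-3,7,11-trimethyl-12-oxododeca-2,6,10-trien-1-yl acetate
Product: 16 (2E,6Z,10E)-12-oxofarnesol [(2E,6Z,10E)-12-hydroxy-2,6,10-trimethyldodeca-2,6,10-trienal; CH2OH = C1, CHO = C12]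
Conditions: K2CO3 (0.2 equiv), MeOH, 0 °C, 1 h
Reagents that add atoms: none
Why: Base-catalysed methanolysis (transesterification) removes the primary acetate without touching the α-branched enal.

**Step 6**
Reactants: 16 (2E,6Z,10E)-12-oxofarnesol; 17 potassium peroxymonosulfate
Product: 19 (2R,3R,6R,7S,10E)-2,3:6,7-diepoxy-1-hydroxy-3,7,11-trimethyldodec-10-en-12-al, via 6,7-monoepoxide 18 (not isolated)
Conditions: 1,2:4,5-di-O-isopropylidene-β-D-erythro-2,3-hexodiulo-2,6-pyranose (D-fructose-derived Shi ketone, 0.6 equiv), KHSO5 (as 2KHSO5·KHSO4·K2SO4, 3 equiv), K2CO3, n-Bu4NHSO4 (5 mol %), MeCN–CH2(OMe)2 1:2, aq. Na2B4O7/Na2EDTA buffer, pH 10.5, −5 → 0 °C, 2 h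
Reagents that add atoms: potassium peroxymonosulfate, [K+].[O-]S(=O)(=O)OO
Why: Shi asymmetric epoxidation: the chiral dioxirane attacks both electron-rich trisubstituted olefins through the spiro transition state with the olefinic hydrogen next to the spiroketal, so the same face is taken at C2 and C6 (2R,3R from the E-olefin, 6R,7S from the Z-olefin), and the enal olefin is too electron-poor to react.

**Step 7**
Reactants: 19 (2R,3R,6R,7S,10E)-2,3:6,7-diepoxy-1-hydroxy-3,7,11-trimethyldodec-10-en-12-al; 20 2,3-dimethylbut-1-ene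
Product: 22 (2R,3R,6R,7S,10E,12R)-2,3:6,7-diepoxy-3,7,11,15-tetramethyl-14-methylidenehexadec-10-ene-1,12-diol (target), via C12 borinate ester 21 (not isolated)
Conditions: 20 (6 equiv), n-BuLi, KOt-Bu (2.6 equiv each), THF, −78 → −45 °C; (+)-Ipc2BOMe [from (−)-α-pinene] (3.0 equiv), −78 °C; BF3·OEt2 (3.0 equiv), −78 °C; 19, −78 °C, 4 h; then pH 7 phosphate buffer, MeOH, 30% H2O2, 0 °C → rt
Reagents that add atoms: 2,3-dimethylbut-1-ene, C=C(C)C(C)C
Why: Brown asymmetric allylboration: the 2-isopropylallylborane carrying isopinocampheyl groups from (−)-α-pinene adds through a chair six-membered transition state to the Re face of the aldehyde (the enantiomeric reagent gives the S alcohol from benzaldehyde, whose CIP pattern the enal shares) and sets 12R under reagent control, with the oxiranes inert at −78 °C and the free hydroxyl at most consuming excess reagent.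

**Compound list**
1 | nerol, (2Z)-3,7-dimethylocta-2,6-dien-1-ol | CC(C)=CCC/C(C)=C\CO | starting material
2 | phosphorus tribromide | BrP(Br)Br | starting material
3 | neryl bromide, (2Z)-1-bromo-3,7-dimethylocta-2,6-diene | CC(C)=CCC/C(C)=C\CBr | intermediate
4 | propyne | CC#C | starting material
5 | lithium acetylide of 6 | CC(C)=CCC/C(C)=C\CCC#C[Li] | intermediate
6 | (5Z)-6,10-dimethylundeca-5,9-dien-1-yne | CC(C)=CCC/C(C)=C\CCC#C | intermediate
7 | trimethylaluminium | C[Al](C)C | starting material
8 | paraformaldehyde (formaldehyde unit) | C=O | starting material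
9 | acetic anhydride | CC(=O)OC(C)=O | starting material
10 | dimethyl[(1E,5Z)-2,6,10-trimethylundeca-1,5,9-trienyl]alane | CC(C)=CCC/C(C)=C\CC/C(C)=C/[Al](C)C | intermediate
11 | lithium butyl(dimethyl)[(1E,5Z)-2,6,10-trimethylundeca-1,5,9-trienyl]aluminate | CC(C)=CCC/C(C)=C\CC/C(C)=C/[Al-](C)(C)CCCC.[Li+] | intermediate
12 | lithium butyl(dimethyl)[(2E,6Z)-farnesyloxy]aluminate | CC(C)=CCC/C(C)=C\CC/C(C)=C/CO[Al-](C)(C)CCCC.[Li+] | intermediate
13 | (2E,6Z)-farnesyl acetate | CC(C)=CCC/C(C)=C\CC/C(C)=C/COC(C)=O | intermediate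
14 | selenium dioxide | O=[Se]=O | starting material
15 | (2E,6Z,10E)-3,7,11-trimethyl-12-oxododeca-2,6,10-trien-1-yl acetate | O=C/C(C)=C/CC/C(C)=C\CC/C(C)=C/COC(C)=O | intermediate
16 | (2E,6Z,10E)-12-oxofarnesol | O=C/C(C)=C/CC/C(C)=C\CC/C(C)=C/CO | intermediate
17 | potassium peroxymonosulfate | [K+].[O-]S(=O)(=O)OO | starting material
18 | (6R,7S)-6,7-epoxide of 16 (2E,10E) | O=C/C(C)=C/CC[C@]1(C)O[C@@H]1CC/C(C)=C/CO | intermediate
19 | (2R,3R,6R,7S,10E)-2,3:6,7-diepoxy-1-hydroxy-3,7,11-trimethyldodec-10-en-12-al | O=C/C(C)=C/CC[C@]1(C)O[C@@H]1CC[C@@]1(C)O[C@@H]1CO | intermediate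
20 | 2,3-dimethylbut-1-ene | C=C(C)C(C)C | starting material
21 | 12-O-diisopinocampheylboryl derivative of 22 | C=C(C[C@@H](OB([C@H]3C[C@H]4C[C@@H]([C@@H]3C)C4(C)C)[C@H]5C[C@H]6C[C@@H]([C@@H]5C)C6(C)C)/C(C)=C/CC[C@]1(C)O[C@@H]1CC[C@@]1(C)O[C@@H]1CO)C(C)C | intermediate
22 | (2R,3R,6R,7S,10E,12R)-2,3:6,7-diepoxy-3,7,11,15-tetramethyl-14-methylidenehexadec-10-ene-1,12-diol | C=C(C[C@@H](O)/C(C)=C/CC[C@]1(C)O[C@@H]1CC[C@@]1(C)O[C@@H]1CO)C(C)C | target

**Totals**
Total step count: 7. Longest linear sequence: 7 steps (from nerol).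

**Three steps most likely to fail**

Step 6 (double epoxidation). The risks are incomplete or poorly face-selective epoxidation at the allylic-alcohol olefin, lower selectivity at the Z olefin, and oxidation of the enal aldehyde by peroxymonosulfate. The fallback sets out from 16 and comes back at 19. Sharpless asymmetric epoxidation of 16 [Ti(OiPr)4, D-(−)-diethyl tartrate, t-BuOOH, 4 Å sieves, CH2Cl2, −20 °C] touches only the allylic alcohol and gives (2R,3R)-2,3-epoxy-12-oxo-(6Z,10E)-farnesol F1. A single Shi epoxidation of the one remaining electron-rich olefin of F1, under the step 6 conditions with half the oxidant, then gives 19. This fallback does not remove the aldehyde's exposure to peroxymonosulfate.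

Step 7 (allylboration). The risks are an untested 2-isopropylallylborane, a substrate with a free hydroxyl, and two acid-sensitive oxiranes. The fallback sets out from 19 and comes back at 22. 2-Isopropylallylpotassium (3 equiv, THF, −78 °C) is added directly to 19 without stereocontrol to give the C12-epimeric diol mixture F2. MnO2 (CH2Cl2, rt) oxidises only the allylic C12 alcohol to the enone (2R,3R,6R,7S,10E)-2,3:6,7-diepoxy-1-hydroxy-3,7,11,15-tetramethyl-14-methylidenehexadec-10-en-12-one F3. Corey–Bakshi–Shibata reduction of F3 with (S)-1-methyl-3,3-diphenyltetrahydro-1H,3H-pyrrolo[1,2-c][1,3,2]oxazaborole and catecholborane (toluene, −78 °C), with the alkenyl group as the large substituent, gives the 12R alcohol 22.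

Step 3 (one-flask carboalumination, hydroxymethylation and acetylation). The risk is that the aluminium alkoxide acetylates poorly in the presence of residual alkylaluminium species. The fallback sets out from 3, leaves out 6, and comes back at 13. Alkylation of ethyl acetoacetate with 3 (NaOEt, EtOH) gives ethyl (4Z)-2-acetyl-5,9-dimethyldeca-4,8-dienoate F4. Saponification and decarboxylation (aq. NaOH, then H3O+, heat) give nerylacetone F5. Horner–Wadsworth–Emmons olefination with triethyl phosphonoacetate (NaH, THF) gives ethyl (2E,6Z)-farnesoate F6 after removal of the minor 2Z isomer on silica. Reduction with i-Bu2AlH (CH2Cl2, −78 °C) gives (2E,6Z)-farnesol F7, and Ac2O/pyridine gives 13.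

**Further compounds**
F1 | step 6 | (2R,3R,6Z,10E)-2,3-epoxy-1-hydroxy-3,7,11-trimethyldodeca-6,10-dien-12-al | O=C/C(C)=C/CC/C(C)=C\CC[C@@]1(C)O[C@@H]1CO
F2 | step 7 | C12-epimeric mixture of 22 | C=C(CC(O)/C(C)=C/CC[C@]1(C)O[C@@H]1CC[C@@]1(C)O[C@@H]1CO)C(C)C
F3 | step 7 | (2R,3R,6R,7S,10E)-2,3:6,7-diepoxy-1-hydroxy-3,7,11,15-tetramethyl-14-methylidenehexadec-10-en-12-one | C=C(CC(=O)/C(C)=C/CC[C@]1(C)O[C@@H]1CC[C@@]1(C)O[C@@H]1CO)C(C)C
F4 | step 3 | ethyl (4Z)-2-acetyl-5,9-dimethyldeca-4,8-dienoate (racemic) | CC(C)=CCC/C(C)=C\CC(C(C)=O)C(=O)OCC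
F5 | step 3 | nerylacetone, (5Z)-6,10-dimethylundeca-5,9-dien-2-one | CC(C)=CCC/C(C)=C\CCC(C)=O
F6 | step 3 | ethyl (2E,6Z)-farnesoate | CC(C)=CCC/C(C)=C\CC/C(C)=C/C(=O)OCC
F7 | step 3 | (2E,6Z)-farnesol | CC(C)=CCC/C(C)=C\CC/C(C)=C/CO
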